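Count the turnovers of this flask: a turnover is one point of starting material consumed, and the question is how many happen and what each one yields.

| setting | eta | flask |
|---|---|---|
| starting material | 0.20 M | 0.20 M |
| coupling partner | 2 equiv | 2.00 equiv |
| protic impurity | 0.010 M | 0.0100 M |
| remark | the very flask that is asked about, followed so far |  |
| time |  | 1.0 h |

eta run (percent of the starting material charged)

| time / min | target / % | starting material / % |
|---|---|---|
| 10.0 | 20.0 | 40.4 |
| 20.0 | 26.5 | 30.0 |
| 25.0 | 27.8 | 27.7 |
| 40.0 | 30.6 | 23.4 |

(scatter of a reading: 0.5 percentage points)

- target is meant together with its crystals
- solid, in amounts per volume of the solution: crystals
- additions bring no volume worth counting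
- the analysis behind the earlier runs scatters by 0.5 percentage points, standard deviation
- reactions considered so far: starting material + coupling partner -> target; starting material + 2 coupling partner -> side product; coupling partner -> decomposed reagent; starting material + protic impurity -> quenched substrate; crystals <-> target

- winter: at 1.0 h add coupling partner, 50.0% of the amount charged, then wait 1.0 h
- spring: change nothing and wait 1.0 h more
- midnight: at 1.0 h add starting material, 50.0% of the amount charged, then wait 1.0 h

1. target, in percent of the starting material first charged, at 1.0 h
2. the option that brings most further target ("none" if no option brings more than 2 percentage points) (winter / spring / midnight / none)
3. target present, in percent of the starting material first charged, after winter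
4. target present, in percent of the starting material first charged, after midnight

I build the flask one process at a time. With the main step alone, each turnover makes a target, so the ceiling is 100 percent.

Now I add the protic impurity, which can take [protic impurity]/[starting material] of the charge:

ceiling = 100 percent less 5.00%

Next comes the side step, which makes some turnovers yield side product. So I define the turnover yield (a selectivity): target gained per point of starting material consumed, read here between 10.0 min and 40.0 min:

yield = 11 percentage points / 17 points = 0.624

This is a reading and carries the scatter of 0.5 points. If the 23.4% of starting material still there at 40.0 min all turned over at this yield, target would reach 45.2%.

Last comes the decay of the coupling partner, and the turnovers do fade. From 10.0 min to 25.0 min there are 13 points, and in the equally long stretch to 40.0 min there are 4.3 points. I continue that ratio of 0.339 per stretch up to 1.0 h: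

further turnovers = 1.7 points

target = 30.6% + 0.624 × 1.7 points = 31.6%

Fresh partner could at most turn over what is left, worth 14 points of target, which is more than the margin of 2 points, so I choose winter.

The forecast gives 32.4%, which is higher than my figure, along with winter, 40.5% and 35.2%: "Fresh partner should convert most of the remaining starting material at about 60% selectivity".

The flask gives 32.7%, and winter is best, bringing 8.4 points against 1.4 points for spring and 3.6 points for midnight, so winter ends at 41.1% and midnight at 36.3%.

    starting material + coupling partner → target (k = 0.00230 /M/s)
    starting material + 2 coupling partner → side product (k = 0.0140 /M²/s)
    coupling partner → decomposed reagent (k = 4.70 × 10⁻⁴ /s)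
    starting material + protic impurity → quenched substrate (k = 0.110 /M/s)
    crystals ⇌ target, rate k5*(cs5 - [target]) while solid is left; crystals form when [target] > cs5 (solubility = 0.0710 M, k = 0.00560 /s)

At 60.0 min this flask holds 21.7% of its starting material and 4.90% of its coupling partner. At 0.624 per turnover, the winter gain counts as 13 points of turnovers, less than the starting material there. In the neighbour charged with 0.050 M, 21.9% of target came from 49.7% of starting material consumed, the quenched 20.0% included, which is 0.440 per turnover over its whole run, against 0.418 over the whole run of this flask.

The runs were computed with constants of no real substance; the scatter is artificial.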